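**Strategy.** The molecule is robinetinidol-(4α→6)-epigallocatechin. The interflavan bond C4(upper)–C6(lower) is made late, between a dihydrorobinetin-derived flavan-3,4-diol and an 8-bromo-capped lower unit. The lower pyran ring is not cyclised directly: its C4 methylene sits between the electron-rich ring A carbon C4a and the oxygenated C3, the signature of a 1,2-aryl shift. A 2-aryl-3-hydroxy-3-(tosyloxymethyl)-2,3-dihydrobenzofuran, made by Norrish–Yang photocyclisation of an aryl glyoxylate, undergoes semipinacol rearrangement: C4a migrates from C3 to the exocyclic CH2, and the five-membered furan ring becomes the six-membered flavan-3-one in one operation. Dynamic kinetic hydrogenation then sets C2 and C3.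

Key step: step 5

Remark: the structure is read as upper unit 2R,3S,4S (2,3-trans-3,4-trans) and lower unit 2R,3R (2,3-cis). TBB denotes the 3,4,5-tris(benzyloxy)benzyl group. Compounds 6 to 9 are racemic. Three molecules of 2 are built into 3 in step 1, so 2 stands there both as reactant and as the source of the added atoms.

**Step 1**
Reactants: 1 phloroglucinol (benzene-1,3,5-triol); 2 3,4,5-tris(benzyloxy)benzyl alcohol (3.3 equiv)
Product: 3 1,3,5-tris(TBB-oxy)benzene
Conditions: 2 (3.3 equiv), PPh3 (3.6 equiv), DIAD (3.6 equiv), THF, 0 °C to rt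
Reagents that add atoms: 3,4,5-tris(benzyloxy)benzyl alcohol (compound 2), OCc1cc(OCc2ccccc2)c(OCc2ccccc2)c(OCc2ccccc2)c1
Why: Threefold Mitsunobu etherification, in which each of the three phenolic hydroxyls takes up one molecule of 2, avoids the C-alkylation seen with phloroglucinol phenoxides and gives a C3-symmetric triether in which either ortho TBB group can later deliver C2 and ring B while the other two protect O5 and O7.

**Step 2**
Reactants: 3 1,3,5-tris(TBB-oxy)benzene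
Product: 5 methyl 2-oxo-2-[2,4,6-tris(TBB-oxy)phenyl]acetate, via aryllithium 4 (not isolated)
Conditions: n-BuLi (1.05 equiv), TMEDA, THF, 0 °C; then added to (CO2Me)2 (3 equiv), THF, −78 °C; 1 M HCl quench
Reagents that add atoms: dimethyl oxalate, COC(=O)C(=O)OC
Why: Directed ortho-lithiation at a ring position flanked by two alkoxy groups (all three positions are equivalent) followed by inverse-addition acylation with an oxalate diester should give the aryl glyoxylate without over-addition.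

**Step 3**
Reactants: 5 methyl 2-oxo-2-[2,4,6-tris(TBB-oxy)phenyl]acetate
Product: 6 methyl 3-hydroxy-2-[3,4,5-tris(benzyloxy)phenyl]-4,6-bis(TBB-oxy)-2,3-dihydrobenzofuran-3-carboxylate (racemic, both C2/C3 diastereomers)
Conditions: hν (365 nm), degassed benzene, rt
Reagents that add atoms: none
Why: Norrish–Yang photocyclisation, in which the excited α-keto ester abstracts a benzylic ether hydrogen from either of the two identical ortho OCH2Ar groups and the 1,5-biradical closes the five-membered ring; C2 and C3 form without control, which is harmless because C3 becomes sp2 in step 5 and C2 is reset in step 6.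

**Step 4**
Reactants: 6 methyl 3-hydroxy-2-[3,4,5-tris(benzyloxy)phenyl]-4,6-bis(TBB-oxy)-2,3-dihydrobenzofuran-3-carboxylate
Product: 7 3-(hydroxymethyl)-2-[3,4,5-tris(benzyloxy)phenyl]-4,6-bis(TBB-oxy)-2,3-dihydrobenzofuran-3-ol
Conditions: LiAlH4, THF, 0 °C; basic aqueous work-up
Reagents that add atoms: none
Why: Hydride reduction of the ester to the primary alcohol leaves the aryl and benzyl ethers and both stereocentres untouched, and the basic work-up protects the dehydration-prone tertiary benzylic alcohol.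

**Step 5**
Reactants: 7 3-(hydroxymethyl)-2-[3,4,5-tris(benzyloxy)phenyl]-4,6-bis(TBB-oxy)-2,3-dihydrobenzofuran-3-ol
Product: 9 racemic 2-[3,4,5-tris(benzyloxy)phenyl]-5,7-bis(TBB-oxy)chroman-3-one, via primary tosylate 8 (not isolated)
Conditions: TsCl, DMAP (cat.), pyridine, 0 °C; crude, then LiClO4, CaCO3, THF, 50 °C
Reagents that add atoms: none
Why: The primary hydroxyl of 7 is tosylated selectively, and on Li+-assisted ionisation the ring A carbon C3a, anti to the C–OTs bond, bridges to the CH2 group (phenonium-type participation by a carbon that has three oxygen donors ortho and para to it) while the C3 hydroxyl pushes, so that C3 ends as the carbonyl carbon. This is a semipinacol (pinacol-type) rearrangement of a 1,2-diol monosulfonate, the reaction type used for one-carbon ring expansion of 1-(sulfonyloxymethyl)cycloalkanols under LiClO4/CaCO3. No ring is closed from an open chain: the five-membered O1–C2–C3–C3a–C7a ring grows into the six-membered O1–C2–C3–C4–C4a–C8a ring by a 1,2-shift that inserts the former exocyclic CH2 as C4. No stereocentre is created, since C3 becomes sp2 and C2 is carried through as a racemate to be set in step 6. The step needs aryl over C2-alkyl migration, and rearrangement over spiro-epoxide closure or dehydration to a benzofuran; the first is secured by the much higher migratory aptitude of the trialkoxyaryl carbon compared with the oxygen-bearing C2, the others by the non-basic medium buffered with CaCO3.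

**Step 6**
Reactants: 9 racemic 2-[3,4,5-tris(benzyloxy)phenyl]-5,7-bis(TBB-oxy)chroman-3-one
Product: 10 (2R,3R)-2-[3,4,5-tris(benzyloxy)phenyl]-5,7-bis(TBB-oxy)chroman-3-ol
Conditions: H2 (50 atm), RuCl2[(R)-Xyl-SDP][(S,S)-DPEN] (1 mol%), t-BuOK (0.3 equiv), i-PrOH/toluene, rt
Reagents that add atoms: none
Why: Asymmetric ketone hydrogenation under dynamic kinetic resolution, in which the α-aryl-α-aryloxy centre C2 epimerises through the enolate while the chiral RuCl2(diphosphine)(diamine) catalyst reduces one antipode from the face anti to the C2 aryl group to give the 2,3-cis alcohol; the catalyst antipode is chosen by analogy with 2-arylcyclohexanones (cis-(1R,2R) corresponds spatially to (2R,3R) here) and is to be confirmed on the first analytical run.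

**Step 7**
Reactants: 10 (2R,3R)-2-[3,4,5-tris(benzyloxy)phenyl]-5,7-bis(TBB-oxy)chroman-3-ol
Product: 11 (2R,3R)-8-bromo-2-[3,4,5-tris(benzyloxy)phenyl]-5,7-bis(TBB-oxy)chroman-3-ol
Conditions: NBS (1.0 equiv), CH2Cl2, −78 to −20 °C
Reagents that add atoms: N-bromosuccinimide, O=C1CCC(=O)N1Br
Why: Electrophilic aromatic bromination should take place at C8 of the phloroglucinol-type ring A, the most nucleophilic and less flanked position of 5,7-dialkoxyflavans, which caps C8 so that only C6 remains for the coupling.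

**Step 8**
Reactants: 12 (+)-dihydrorobinetin, (2R,3R)-3,7-dihydroxy-2-(3,4,5-trihydroxyphenyl)chroman-4-one
Product: 13 (2R,3R)-7-(benzyloxy)-3-hydroxy-2-[3,4,5-tris(benzyloxy)phenyl]chroman-4-one
Conditions: BnBr (4.4 equiv), K2CO3, DMF, rt, under N2
Reagents that add atoms: benzyl bromide, BrCc1ccccc1
Why: Williamson etherification benzylates the four phenolic hydroxyls and leaves the less acidic aliphatic 3-hydroxyl free; C2 and C3 come from the chiral pool.

**Step 9**
Reactants: 13 (2R,3R)-7-(benzyloxy)-3-hydroxy-2-[3,4,5-tris(benzyloxy)phenyl]chroman-4-one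
Product: 14 (2R,3S,4R)-7-(benzyloxy)-2-[3,4,5-tris(benzyloxy)phenyl]chromane-3,4-diol
Conditions: NaBH4, THF/EtOH, 0 °C; aqueous work-up
Reagents that add atoms: none
Why: Borohydride reduction of the aryl ketone should give mainly the all-equatorial 2,3-trans-3,4-trans diol by axial hydride delivery; the C4 configuration is immaterial because C4 is ionised in step 10.

**Step 10**
Reactants: 14 (2R,3S,4R)-7-(benzyloxy)-2-[3,4,5-tris(benzyloxy)phenyl]chromane-3,4-diol; 11 (2R,3R)-8-bromo-2-[3,4,5-tris(benzyloxy)phenyl]-5,7-bis(TBB-oxy)chroman-3-ol (1.5 equiv)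
Product: 15 (2R,3S,4S)-7-(benzyloxy)-2-[3,4,5-tris(benzyloxy)phenyl]-4-{(2R,3R)-8-bromo-3-hydroxy-2-[3,4,5-tris(benzyloxy)phenyl]-5,7-bis(TBB-oxy)chroman-6-yl}chroman-3-ol
Conditions: TMSOTf (0.2 equiv), 4 Å MS, CH2Cl2, −40 °C
Reagents that add atoms: none
Why: Friedel–Crafts-type interflavan coupling, in which the 4-hydroxyl para to the 7-benzyloxy group ionises to a flavan-4-yl cation that can only be attacked by C6 of 11 because C8 is bromine-capped; approach anti to the C3 hydroxyl of the 2,3-trans cation should set the 3,4-trans (4α, 4S) centre.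

**Step 11**
Reactants: 15 protected 8-bromo dimer
Product: 16 robinetinidol-(4α→6)-epigallocatechin (target)
Conditions: H2 (1 atm), Pd(OH)2/C, Et3N (1.5 equiv), THF/MeOH, rt
Reagents that add atoms: none
Why: Hydrogenolysis cleaves the thirteen benzyl ethers, the two TBB aryl ether C–O bonds and the C8–Br bond in one operation, with Et3N trapping HBr so that the acid-labile interflavan bond and the five stereocentres are not touched.

**Compound list**

1 | phloroglucinol (benzene-1,3,5-triol) | Oc1cc(O)cc(O)c1 | starting material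
2 | 3,4,5-tris(benzyloxy)benzyl alcohol (TBB-OH) | OCc1cc(OCc2ccccc2)c(OCc2ccccc2)c(OCc2ccccc2)c1 | starting material
3 | 1,3,5-tris(TBB-oxy)benzene | c1(OCc2cc(OCc3ccccc3)c(OCc3ccccc3)c(OCc3ccccc3)c2)cc(OCc2cc(OCc3ccccc3)c(OCc3ccccc3)c(OCc3ccccc3)c2)cc(OCc2cc(OCc3ccccc3)c(OCc3ccccc3)c(OCc3ccccc3)c2)c1 | intermediate
4 | 2,4,6-tris(TBB-oxy)phenyllithium | [Li]c1c(OCc2cc(OCc3ccccc3)c(OCc3ccccc3)c(OCc3ccccc3)c2)cc(OCc2cc(OCc3ccccc3)c(OCc3ccccc3)c(OCc3ccccc3)c2)cc1OCc1cc(OCc2ccccc2)c(OCc2ccccc2)c(OCc2ccccc2)c1 | intermediate (not isolated)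
5 | methyl 2-oxo-2-[2,4,6-tris(TBB-oxy)phenyl]acetate | COC(=O)C(=O)c1c(OCc2cc(OCc3ccccc3)c(OCc3ccccc3)c(OCc3ccccc3)c2)cc(OCc2cc(OCc3ccccc3)c(OCc3ccccc3)c(OCc3ccccc3)c2)cc1OCc1cc(OCc2ccccc2)c(OCc2ccccc2)c(OCc2ccccc2)c1 | intermediate
6 | methyl 3-hydroxy-2-[3,4,5-tris(benzyloxy)phenyl]-4,6-bis(TBB-oxy)-2,3-dihydrobenzofuran-3-carboxylate (racemic, both diastereomers) | COC(=O)C1(O)C(c2cc(OCc3ccccc3)c(OCc3ccccc3)c(OCc3ccccc3)c2)Oc2cc(OCc3cc(OCc4ccccc4)c(OCc4ccccc4)c(OCc4ccccc4)c3)cc(OCc3cc(OCc4ccccc4)c(OCc4ccccc4)c(OCc4ccccc4)c3)c12 | intermediate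
7 | 3-(hydroxymethyl)-2-[3,4,5-tris(benzyloxy)phenyl]-4,6-bis(TBB-oxy)-2,3-dihydrobenzofuran-3-ol (racemic, both diastereomers) | OCC1(O)C(c2cc(OCc3ccccc3)c(OCc3ccccc3)c(OCc3ccccc3)c2)Oc2cc(OCc3cc(OCc4ccccc4)c(OCc4ccccc4)c(OCc4ccccc4)c3)cc(OCc3cc(OCc4ccccc4)c(OCc4ccccc4)c(OCc4ccccc4)c3)c12 | intermediate
8 | primary tosylate of 7 (racemic, both diastereomers) | Cc1ccc(cc1)S(=O)(=O)OCC1(O)C(c2cc(OCc3ccccc3)c(OCc3ccccc3)c(OCc3ccccc3)c2)Oc2cc(OCc3cc(OCc4ccccc4)c(OCc4ccccc4)c(OCc4ccccc4)c3)cc(OCc3cc(OCc4ccccc4)c(OCc4ccccc4)c(OCc4ccccc4)c3)c12 | intermediate (not isolated)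
9 | racemic 2-[3,4,5-tris(benzyloxy)phenyl]-5,7-bis(TBB-oxy)chroman-3-one | O=C1Cc2c(OCc3cc(OCc4ccccc4)c(OCc4ccccc4)c(OCc4ccccc4)c3)cc(OCc3cc(OCc4ccccc4)c(OCc4ccccc4)c(OCc4ccccc4)c3)cc2OC1c1cc(OCc2ccccc2)c(OCc2ccccc2)c(OCc2ccccc2)c1 | intermediate
10 | (2R,3R)-2-[3,4,5-tris(benzyloxy)phenyl]-5,7-bis(TBB-oxy)chroman-3-ol | O[C@@H]1Cc2c(OCc3cc(OCc4ccccc4)c(OCc4ccccc4)c(OCc4ccccc4)c3)cc(OCc3cc(OCc4ccccc4)c(OCc4ccccc4)c(OCc4ccccc4)c3)cc2O[C@@H]1c1cc(OCc2ccccc2)c(OCc2ccccc2)c(OCc2ccccc2)c1 | intermediate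
11 | (2R,3R)-8-bromo-2-[3,4,5-tris(benzyloxy)phenyl]-5,7-bis(TBB-oxy)chroman-3-ol | O[C@@H]1Cc2c(OCc3cc(OCc4ccccc4)c(OCc4ccccc4)c(OCc4ccccc4)c3)cc(OCc3cc(OCc4ccccc4)c(OCc4ccccc4)c(OCc4ccccc4)c3)c(Br)c2O[C@@H]1c1cc(OCc2ccccc2)c(OCc2ccccc2)c(OCc2ccccc2)c1 | intermediate
12 | (+)-dihydrorobinetin, (2R,3R)-3,7-dihydroxy-2-(3,4,5-trihydroxyphenyl)chroman-4-one | O=C1c2ccc(O)cc2O[C@H](c2cc(O)c(O)c(O)c2)[C@H]1O | starting material
13 | (2R,3R)-7-(benzyloxy)-3-hydroxy-2-[3,4,5-tris(benzyloxy)phenyl]chroman-4-one | O=C1c2ccc(OCc3ccccc3)cc2O[C@H](c2cc(OCc3ccccc3)c(OCc3ccccc3)c(OCc3ccccc3)c2)[C@H]1O | intermediate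
14 | (2R,3S,4R)-7-(benzyloxy)-2-[3,4,5-tris(benzyloxy)phenyl]chromane-3,4-diol | O[C@@H]1c2ccc(OCc3ccccc3)cc2O[C@H](c2cc(OCc3ccccc3)c(OCc3ccccc3)c(OCc3ccccc3)c2)[C@H]1O | intermediate
15 | protected 8-bromo dimer: upper unit (2R,3S,4S) tetra-O-benzyl robinetinidol linked C4→C6 to lower unit (2R,3R) 11 | O(Cc1ccccc1)c1ccc2c(c1)O[C@H](c1cc(OCc3ccccc3)c(OCc3ccccc3)c(OCc3ccccc3)c1)[C@@H](O)[C@@H]2c1c(OCc3cc(OCc4ccccc4)c(OCc4ccccc4)c(OCc4ccccc4)c3)c(Br)c2c(c1OCc1cc(OCc3ccccc3)c(OCc3ccccc3)c(OCc3ccccc3)c1)C[C@@H](O)[C@@H](c1cc(OCc3ccccc3)c(OCc3ccccc3)c(OCc3ccccc3)c1)O2 | intermediate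
16 | robinetinidol-(4α→6)-epigallocatechin | Oc1ccc2c(c1)O[C@H](c1cc(O)c(O)c(O)c1)[C@@H](O)[C@@H]2c1c(O)cc2c(c1O)C[C@@H](O)[C@@H](c1cc(O)c(O)c(O)c1)O2 | target

**Step count.** Total: 11 steps. Longest linear sequence: 9 steps (steps 1 to 7, then 10 and 11); steps 8 and 9 form the short branch.

**Steps most likely to fail**

Step 5. The tertiary benzylic C3 hydroxyl may ionise with loss of water and aromatisation to a benzofuran, or the tosylate may close to the spiro-epoxide, before the aryl carbon migrates. The fallback keeps the same 1,2-aryl shift but drives it with a diazonium leaving group (Tiffeneau–Demjanov ring expansion). It sets out from 6: ammonolysis (NH3, MeOH) should give the hydroxy carboxamide F1, LiAlH4 reduction the 3-(aminomethyl)-2,3-dihydrobenzofuran-3-ol F2, and diazotisation (NaNO2, aqueous AcOH, 0 °C) releases dinitrogen at a temperature at which the tertiary alcohol should stay intact. The route is rejoined at 9.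

Step 6. Racemisation at C2 may be slower than reduction, or the catalyst may discriminate the two faces poorly, so that enantiomeric or cis/trans purity is eroded; the ketone may also degrade under base. The fallback separates the two tasks and sets out from 9. Substrate-controlled reduction with LiBH(s-Bu)3 (THF, −78 °C), which attacks anti to the C2 aryl group, should give the racemic cis alcohol, that is 10 together with its (2S,3S) enantiomer F3. Esterification of the mixture with (S)-2-methoxy-2-phenylacetic acid (DCC, DMAP cat., CH2Cl2, 0 °C) should give two diastereomeric esters, the (2R,3R) ester F4 and the (2S,3S) ester F5, which are separated by chromatography on silica. Methanolysis of F4 (K2CO3, MeOH/THF, rt) returns the route at 10.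

Step 10. Attack at the doubly flanked C6 may be slow, so that the cation self-condenses or reacts reversibly and facial selectivity at C4 (4α against 4β) is lost under the equilibrating acid.

**Further compounds**

F1 | step 5 | 3-hydroxy-2-[3,4,5-tris(benzyloxy)phenyl]-4,6-bis(TBB-oxy)-2,3-dihydrobenzofuran-3-carboxamide (racemic) | NC(=O)C1(O)C(c2cc(OCc3ccccc3)c(OCc3ccccc3)c(OCc3ccccc3)c2)Oc2cc(OCc3cc(OCc4ccccc4)c(OCc4ccccc4)c(OCc4ccccc4)c3)cc(OCc3cc(OCc4ccccc4)c(OCc4ccccc4)c(OCc4ccccc4)c3)c12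
F2 | step 5 | 3-(aminomethyl)-2-[3,4,5-tris(benzyloxy)phenyl]-4,6-bis(TBB-oxy)-2,3-dihydrobenzofuran-3-ol (racemic) | NCC1(O)C(c2cc(OCc3ccccc3)c(OCc3ccccc3)c(OCc3ccccc3)c2)Oc2cc(OCc3cc(OCc4ccccc4)c(OCc4ccccc4)c(OCc4ccccc4)c3)cc(OCc3cc(OCc4ccccc4)c(OCc4ccccc4)c(OCc4ccccc4)c3)c12
F3 | step 6 | (2S,3S)-2-[3,4,5-tris(benzyloxy)phenyl]-5,7-bis(TBB-oxy)chroman-3-ol (enantiomer of 10) | O[C@H]1Cc2c(OCc3cc(OCc4ccccc4)c(OCc4ccccc4)c(OCc4ccccc4)c3)cc(OCc3cc(OCc4ccccc4)c(OCc4ccccc4)c(OCc4ccccc4)c3)cc2O[C@H]1c1cc(OCc2ccccc2)c(OCc2ccccc2)c(OCc2ccccc2)c1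
F4 | step 6 | (2R,3R)-2-[3,4,5-tris(benzyloxy)phenyl]-5,7-bis(TBB-oxy)chroman-3-yl (S)-2-methoxy-2-phenylacetate | O=C(O[C@@H]1Cc2c(OCc3cc(OCc4ccccc4)c(OCc4ccccc4)c(OCc4ccccc4)c3)cc(OCc3cc(OCc4ccccc4)c(OCc4ccccc4)c(OCc4ccccc4)c3)cc2O[C@@H]1c1cc(OCc2ccccc2)c(OCc2ccccc2)c(OCc2ccccc2)c1)[C@@H](OC)c1ccccc1
F5 | step 6 | (2S,3S)-2-[3,4,5-tris(benzyloxy)phenyl]-5,7-bis(TBB-oxy)chroman-3-yl (S)-2-methoxy-2-phenylacetate | O=C(O[C@H]1Cc2c(OCc3cc(OCc4ccccc4)c(OCc4ccccc4)c(OCc4ccccc4)c3)cc(OCc3cc(OCc4ccccc4)c(OCc4ccccc4)c(OCc4ccccc4)c3)cc2O[C@H]1c1cc(OCc2ccccc2)c(OCc2ccccc2)c(OCc2ccccc2)c1)[C@@H](OC)c1ccccc1
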